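**Retrosynthetic overview**
1. The target is numbered as a 7-oxabicyclo[4.1.0]heptane (C1 methyl/epoxide, C2 ketone, C3 O-angelate, C4 side chain, C5 CH2, C6 epoxide CH). End game: the C2 ketone comes from the C2 alcohol, whose hydroxyl first directs the C1–C6 epoxidation; that alcohol comes from Luche reduction of a 6-acyloxy-2-methylcyclohex-2-enone; both angelates are put on one diol.
2. Side chain: the C(=CH2)–CH(OH) bond is made by asymmetric Ni/Cr coupling of an enol triflate with 4-methylpent-3-enal; no protecting group is used anywhere.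
3. The enone comes from a 7-oxabicyclo[2.2.1]heptan-2-one by strain-releasing β-elimination: the oxygen bridge between C3 and C6 opens at C6 and stays on C3.
4. Key disconnection: bonds C5–C6 and C3–C4, by a dearomatizing Diels–Alder reaction of 3-methylfuran with an acrylate. The enabling feature is the arc C6–C1(Me)–C2–C3, which carries oxygen on both end carbons (epoxide O on C6, ester O on C3) and the methyl on C1; it is a masked 3-methylfuran whose ring oxygen becomes O–C3.
5. Ring order: the cyclohexane first (as the oxanorbornene), the oxirane last.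

Key step: step 1

Assumption: the senses of induction of the chiral catalyst in step 1 and of the chiral ligand in step 7 are taken as drawn; if either proves opposite, its mirror-image form is used and nothing else changes.

Step 1
Reactants: 1 3-methylfuran (excess); 2 2,2,2-trifluoroethyl acrylate
Product: 3 2,2,2-trifluoroethyl (1R,2R,4R)-5-methyl-7-oxabicyclo[2.2.1]hept-5-ene-2-carboxylate (2-endo)
Conditions: (S)-oxazaborolidinium triflimide [from (S)-α,α-diphenylprolinol, o-tolylboroxine and HNTf2] (10 mol %), CH2Cl2, −78 °C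
Reagents that add atoms: none
Why: The Lewis-acid-bound acrylate and the furan combine in a concerted but asynchronous normal-demand [4+2] cycloaddition (Diels–Alder reaction); the closest known reaction type is the oxazaborolidinium-catalysed Diels–Alder reaction of furans with trifluoroethyl acrylate. The six-membered carbocycle is closed intermolecularly in the suprafacial [4+2] mode, and because the diene is a ring it appears as the 7-oxabicyclo[2.2.1]heptene. The two bridgehead centres follow from cis addition across furan C2 and C5, the ester-bearing centre is placed endo (anti to the oxygen bridge) by the kinetically controlled low-temperature transition state, and the absolute sense is fixed by the catalyst, which shields one face of the coordinated acrylate. Regioselectivity is needed and is secured by the 3-methyl group: the more nucleophilic furan C2 next to it bonds first to the acrylate β-carbon, which puts the ester on the carbon 1,4 to the methyl-bearing carbon. The activated trifluoroethyl ester allows reaction at −78 °C, which should suppress cycloreversion (loss of endo selectivity) and Friedel–Crafts alkylation of the furan; minor exo and regioisomers should be removable by chromatography.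

Step 2
Reactants: 3 2,2,2-trifluoroethyl (1R,2R,4R)-5-methyl-7-oxabicyclo[2.2.1]hept-5-ene-2-carboxylate
Product: 5 1-[(1R,2R,4R)-5-methyl-7-oxabicyclo[2.2.1]hept-5-en-2-yl]ethan-1-one, via Weinreb amide 4 (not isolated)
Conditions: MeNH(OMe)·HCl, iPrMgCl, THF, −20 °C; then MeMgCl, −20 to 0 °C; aq. NH4Cl; product kept cold
Reagents that add atoms: methylmagnesium chloride (C[Mg]Cl)
Why: The magnesium amide converts the activated ester into Weinreb amide 4, whose chelated tetrahedral adduct with MeMgCl collapses only on work-up to the methyl ketone (one-pot Weinreb ketone synthesis), and the nucleophilic, weakly basic reagents should not enolize C2, so the three stereocentres are untouched.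

Step 3
Reactants: 5 1-[(1R,2R,4R)-5-methyl-7-oxabicyclo[2.2.1]hept-5-en-2-yl]ethan-1-one
Product: 7 1-[(1R,2R,4R)-5-methyl-7-oxabicyclo[2.2.1]hept-5-en-2-yl]ethenyl trifluoromethanesulfonate, via potassium enolate 6 (not isolated)
Conditions: KN(SiMe3)2, THF, −78 °C; then PhNTf2, −78 to 0 °C
Reagents that add atoms: N-phenylbis(trifluoromethanesulfonimide) (O=S(=O)(N(c1ccccc1)S(=O)(=O)C(F)(F)F)C(F)(F)F)
Why: Kinetic deprotonation at the unhindered methyl group and O-sulfonylation of enolate 6 (kinetic enol triflate formation) give the terminal alkenyl triflate, which masks the ketone for the next step and is the handle for the later Nozaki–Hiyama–Kishi coupling; no stereocentre is formed.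

Step 4
Reactants: 7 1-[(1R,2R,4R)-5-methyl-7-oxabicyclo[2.2.1]hept-5-en-2-yl]ethenyl trifluoromethanesulfonate
Product: 9 1-[(1S,2R,4R,5R,6R)-6-hydroxy-5-methyl-7-oxabicyclo[2.2.1]heptan-2-yl]ethenyl trifluoromethanesulfonate, via alkylborane 8 (not isolated)
Conditions: BH3·THF (1.0 equiv), THF, −20 to 0 °C; then NaBO3·4H2O, THF/H2O, rt
Reagents that add atoms: sodium perborate tetrahydrate ([Na+].[Na+].O[B-]1(O)OO[B-](O)(O)OO1)
Why: Hydroboration–oxidation: borane should add to the strained, more electron-rich ring alkene in preference to the triflate-deactivated alkene, with boron on the less substituted carbon from the exo face (syn to the oxygen bridge), so that oxidation with retention gives the 6-exo-hydroxyl and the 5-endo-methyl; perborate is mild enough for the triflate.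

Step 5
Reactants: 9 1-[(1S,2R,4R,5R,6R)-6-hydroxy-5-methyl-7-oxabicyclo[2.2.1]heptan-2-yl]ethenyl trifluoromethanesulfonate
Product: 11 1-[(1R,6S)-6-hydroxy-4-methyl-5-oxocyclohex-3-en-1-yl]ethenyl trifluoromethanesulfonate, via bridged ketone 10 (not isolated)
Conditions: Dess–Martin periodinane, pyridine, CH2Cl2, 0 °C to rt; then DBU (cat.), 0 °C
Reagents that add atoms: none
Why: Dess–Martin oxidation gives bridged ketone 10, and base then removes its only enolizable proton (on the methyl-bearing carbon), so that an E1cB β-elimination driven by release of the bicyclic strain opens the oxygen bridge to the 2-methyl-2-enone and leaves the oxygen on the other bridgehead as a hydroxyl of unchanged configuration, trans to the neighbouring carbon substituent.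

Step 6
Reactants: 12 4-methylpent-3-en-1-ol
Product: 13 4-methylpent-3-enal
Conditions: Dess–Martin periodinane, pyridine, CH2Cl2, 0 °C; used at once as a solution
Reagents that add atoms: none
Why: Dess–Martin oxidation under buffered, non-basic conditions should give the β,γ-unsaturated aldehyde without migration of the double bond into conjugation; no stereocentre is involved.

Step 7
Reactants: 11 1-[(1R,6S)-6-hydroxy-4-methyl-5-oxocyclohex-3-en-1-yl]ethenyl trifluoromethanesulfonate; 13 4-methylpent-3-enal
Product: 14 (5S,6S)-6-hydroxy-5-[(3S)-3-hydroxy-6-methylhepta-1,5-dien-2-yl]-2-methylcyclohex-2-en-1-one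
Conditions: CrCl2 (4 equiv), NiCl2 (2 mol %), chiral oxazoline–sulfonamide ligand (4.4 equiv), Et3N, THF, rt
Reagents that add atoms: none
Why: Nozaki–Hiyama–Kishi coupling: nickel inserts into the C–OTf bond, transmetalation gives an alkenylchromium species that adds to the aldehyde and tolerates the enone and the free hydroxyl, and the chiral ligand on chromium controls the aldehyde face so that the new carbinol centre is S.

Step 8
Reactants: 14 (5S,6S)-6-hydroxy-5-[(3S)-3-hydroxy-6-methylhepta-1,5-dien-2-yl]-2-methylcyclohex-2-en-1-one; 15 angelic acid [(2Z)-2-methylbut-2-enoic acid] (two equivalents are consumed, one per hydroxyl)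
Product: 17 (1S,6S)-3-methyl-6-[(3S)-6-methyl-3-{[(2Z)-2-methylbut-2-enoyl]oxy}hepta-1,5-dien-2-yl]-2-oxocyclohex-3-en-1-yl (2Z)-2-methylbut-2-enoate, via side-chain mono-angelate 16 (not isolated)
Conditions: 15 (3 equiv), 2,4,6-trichlorobenzoyl chloride (3 equiv), Et3N, toluene, rt; then 14, 75 °C (no DMAP)
Reagents that add atoms: angelic acid, second equivalent of 15 (C/C=C(/C)C(=O)O)
Why: Yamaguchi-type mixed-anhydride esterification with an excess of the preformed anhydride acylates first the more nucleophilic side-chain carbinol (mono-angelate 16) and then the α-ketol hydroxyl in the same flask, so that two molecules of 15 end up in the product, and DMAP-free conditions are the ones known to install angelates without Z-to-E isomerization to tiglates; no stereocentre changes.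

Step 9
Reactants: 17 the bis-angelate enone
Product: 18 (1S,2S,6S)-2-hydroxy-3-methyl-6-[(3S)-6-methyl-3-{[(2Z)-2-methylbut-2-enoyl]oxy}hepta-1,5-dien-2-yl]cyclohex-3-en-1-yl (2Z)-2-methylbut-2-enoate
Conditions: NaBH4, CeCl3·7H2O, MeOH, −78 °C; AcOH quench
Reagents that add atoms: none
Why: Luche reduction: 1,2-selective hydride delivery along the axial trajectory of the half-chair that carries both ring substituents equatorial should give the pseudo-equatorial alcohol, trans to the adjacent acyloxy group and cis to the side chain (the sense seen in the reduction of carvone to cis-carveol).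

Step 10
Reactants: 18 the allylic alcohol
Product: 19 (1R,2R,3S,4S,6S)-2-hydroxy-1-methyl-4-[(3S)-6-methyl-3-{[(2Z)-2-methylbut-2-enoyl]oxy}hepta-1,5-dien-2-yl]-7-oxabicyclo[4.1.0]heptan-3-yl (2Z)-2-methylbut-2-enoate
Conditions: VO(acac)2 (5 mol %), tBuOOH, CH2Cl2, 0 °C to rt
Reagents that add atoms: tert-butyl hydroperoxide (CC(C)(C)OO)
Why: Hydroxyl-directed, vanadium-catalysed epoxidation delivers oxygen to the ring alkene syn to the allylic hydroxyl, which fixes both epoxide centres on the face of the side chain, and it should leave the isolated alkenes and the electron-poor angelates untouched.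

Step 11
Reactants: 19 the epoxy alcohol
Product: 20 (1S,3S,4S,6S)-1-methyl-4-[(3S)-6-methyl-3-{[(2Z)-2-methylbut-2-enoyl]oxy}hepta-1,5-dien-2-yl]-2-oxo-7-oxabicyclo[4.1.0]heptan-3-yl (2Z)-2-methylbut-2-enoate (target)
Conditions: Dess–Martin periodinane, pyridine, CH2Cl2, 0 °C to rt
Reagents that add atoms: none
Why: Dess–Martin oxidation of the epoxy alcohol to the α,β-epoxy ketone under buffered neutral conditions should complete the target without epimerizing the α-acyloxy centre or opening the epoxide.

**Compound list**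
1 | 3-methylfuran | Cc1ccoc1 | starting material
2 | 2,2,2-trifluoroethyl acrylate | C=CC(=O)OCC(F)(F)F | starting material
3 | 2,2,2-trifluoroethyl (1R,2R,4R)-5-methyl-7-oxabicyclo[2.2.1]hept-5-ene-2-carboxylate (endo ester) | O=C(OCC(F)(F)F)[C@@H]1C[C@@H]2C(C)=C[C@H]1O2 | intermediate
4 | (1R,2R,4R)-N-methoxy-N,5-dimethyl-7-oxabicyclo[2.2.1]hept-5-ene-2-carboxamide (Weinreb amide, not isolated) | CON(C)C(=O)[C@@H]1C[C@@H]2C(C)=C[C@H]1O2 | intermediate
5 | 1-[(1R,2R,4R)-5-methyl-7-oxabicyclo[2.2.1]hept-5-en-2-yl]ethan-1-one | CC(=O)[C@@H]1C[C@@H]2C(C)=C[C@H]1O2 | intermediate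
6 | potassium enolate of 5 on the methyl side (not isolated) | [K+].[O-]C(=C)[C@@H]1C[C@@H]2C(C)=C[C@H]1O2 | intermediate
7 | 1-[(1R,2R,4R)-5-methyl-7-oxabicyclo[2.2.1]hept-5-en-2-yl]ethenyl trifluoromethanesulfonate | C=C(OS(=O)(=O)C(F)(F)F)[C@@H]1C[C@@H]2C(C)=C[C@H]1O2 | intermediate
8 | monoalkylborane: 9 with BH2 in place of the 6-exo-hydroxyl (not isolated) | C=C(OS(=O)(=O)C(F)(F)F)[C@@H]1C[C@@H]2[C@H](C)[C@@H](B)[C@H]1O2 | intermediate
9 | 1-[(1S,2R,4R,5R,6R)-6-hydroxy-5-methyl-7-oxabicyclo[2.2.1]heptan-2-yl]ethenyl trifluoromethanesulfonate (6-exo-hydroxyl, 5-endo-methyl) | C=C(OS(=O)(=O)C(F)(F)F)[C@@H]1C[C@@H]2[C@H](C)[C@@H](O)[C@H]1O2 | intermediate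
10 | 1-[(1S,2R,4R,5S)-5-methyl-6-oxo-7-oxabicyclo[2.2.1]heptan-2-yl]ethenyl trifluoromethanesulfonate (bridged ketone, not isolated) | C=C(OS(=O)(=O)C(F)(F)F)[C@@H]1C[C@@H]2[C@H](C)C(=O)[C@H]1O2 | intermediate
11 | 1-[(1R,6S)-6-hydroxy-4-methyl-5-oxocyclohex-3-en-1-yl]ethenyl trifluoromethanesulfonate | C=C(OS(=O)(=O)C(F)(F)F)[C@@H]1CC=C(C)C(=O)[C@H]1O | intermediate
12 | 4-methylpent-3-en-1-ol | CC(C)=CCCO | starting material
13 | 4-methylpent-3-enal | CC(C)=CCC=O | intermediate
14 | (5S,6S)-6-hydroxy-5-[(3S)-3-hydroxy-6-methylhepta-1,5-dien-2-yl]-2-methylcyclohex-2-en-1-one | C=C([C@H](CC=C(C)C)O)[C@@H]1CC=C(C)C(=O)[C@H]1O | intermediate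
15 | angelic acid, (2Z)-2-methylbut-2-enoic acid | C/C=C(/C)C(=O)O | starting material
16 | (3S)-2-[(1S,6S)-6-hydroxy-4-methyl-5-oxocyclohex-3-en-1-yl]-6-methylhepta-1,5-dien-3-yl (2Z)-2-methylbut-2-enoate (side-chain mono-angelate, not isolated) | C=C([C@H](CC=C(C)C)OC(=O)/C(C)=C\C)[C@@H]1CC=C(C)C(=O)[C@H]1O | intermediate
17 | (1S,6S)-3-methyl-6-[(3S)-6-methyl-3-{[(2Z)-2-methylbut-2-enoyl]oxy}hepta-1,5-dien-2-yl]-2-oxocyclohex-3-en-1-yl (2Z)-2-methylbut-2-enoate | C=C([C@H](CC=C(C)C)OC(=O)/C(C)=C\C)[C@@H]1CC=C(C)C(=O)[C@H]1OC(=O)/C(C)=C\C | intermediate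
18 | (1S,2S,6S)-2-hydroxy-3-methyl-6-[(3S)-6-methyl-3-{[(2Z)-2-methylbut-2-enoyl]oxy}hepta-1,5-dien-2-yl]cyclohex-3-en-1-yl (2Z)-2-methylbut-2-enoate | C=C([C@H](CC=C(C)C)OC(=O)/C(C)=C\C)[C@@H]1CC=C(C)[C@H](O)[C@H]1OC(=O)/C(C)=C\C | intermediate
19 | (1R,2R,3S,4S,6S)-2-hydroxy-1-methyl-4-[(3S)-6-methyl-3-{[(2Z)-2-methylbut-2-enoyl]oxy}hepta-1,5-dien-2-yl]-7-oxabicyclo[4.1.0]heptan-3-yl (2Z)-2-methylbut-2-enoate | C=C([C@H](CC=C(C)C)OC(=O)/C(C)=C\C)[C@@H]1C[C@@H]2O[C@]2(C)[C@H](O)[C@H]1OC(=O)/C(C)=C\C | intermediate
20 | (1S,3S,4S,6S)-1-methyl-4-[(3S)-6-methyl-3-{[(2Z)-2-methylbut-2-enoyl]oxy}hepta-1,5-dien-2-yl]-2-oxo-7-oxabicyclo[4.1.0]heptan-3-yl (2Z)-2-methylbut-2-enoate | C=C([C@H](CC=C(C)C)OC(=O)/C(C)=C\C)[C@@H]1C[C@@H]2O[C@]2(C)C(=O)[C@H]1OC(=O)/C(C)=C\C | target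

**Step count**
Total steps: 11 (including step 6, the preparation of aldehyde 13). Longest linear sequence: 10 steps (steps 1–5 and 7–11, from 1 and 2).

**Steps most likely to fail, with fallbacks**

Step 1 (key Diels–Alder reaction). What may go wrong: cycloreversion and re-addition eroding the endo selectivity; conjugate (Friedel–Crafts) alkylation of the electron-rich furan at C2 by the strongly activated acrylate instead of ring closure; partial addition in the other orientation, giving the 6-methyl regioisomer. Fallback, setting out from 1: the dienophile is changed to a chelating one, commercially available 3-acryloyl-1,3-oxazolidin-2-one, under two-point binding by the milder divalent copper catalyst [Cu((R,R)-tBu-box)](SbF6)2 in CH2Cl2 at −78 °C. This should give the endo imide 3-{[(1R,2R,4R)-5-methyl-7-oxabicyclo[2.2.1]hept-5-en-2-yl]carbonyl}-1,3-oxazolidin-2-one F1. Transamidation with MeNH(OMe)·HCl and AlMe3 gives Weinreb amide 4, now isolated, and MeMgCl brings the fallback back to the route at 5.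

Step 4 (hydroboration in the presence of the enol triflate). What may go wrong: loss of chemoselectivity, that is, borane adding to the alkenyl triflate double bond (followed by β-elimination of triflate) in competition with the ring alkene. Fallback, setting out from 3: the ring alkene is hydroborated at the ester stage, where it is the only alkene, and the hydroxyl is carried as a silyl ether. BH3·THF gives the ester alkylborane F2, and perborate gives 2,2,2-trifluoroethyl (1S,2R,4R,5R,6R)-6-hydroxy-5-methyl-7-oxabicyclo[2.2.1]heptane-2-carboxylate F3. Et3SiCl and imidazole give its triethylsilyl ether F4. MeNH(OMe)·HCl with iPrMgCl, then MeMgCl, give through the silyl-protected Weinreb amide F5 the silyl-protected methyl ketone F6. KN(SiMe3)2, then PhNTf2, give through the silyl-protected potassium enolate F7 the silyl-protected enol triflate F8. HF·pyridine in THF removes the silyl group and the fallback comes back to the route at 9.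

Step 7 (Ni/Cr coupling). What may go wrong: poor facial selectivity at the new carbinol carbon when the ligand is mismatched with the resident stereocentres; double-bond migration or enolization of the β,γ-unsaturated aldehyde; reduction of the α-ketol by divalent chromium. Fallback, setting out from 11: the carbinol is made by reagent-controlled allylation and the prenyl terminus by metathesis. Reductive carbonylation of the triflate (Pd(OAc)2, dppp, CO, Et3SiH, Et3N, DMF) gives the enal 2-[(1S,6S)-6-hydroxy-4-methyl-5-oxocyclohex-3-en-1-yl]prop-2-enal F9. B-allyldiisopinocampheylborane of the appropriate antipode (Et2O, −78 °C, ethanolamine work-up) gives (5S,6S)-6-hydroxy-5-[(3S)-3-hydroxyhexa-1,5-dien-2-yl]-2-methylcyclohex-2-en-1-one F10. Cross-metathesis with 2-methyl-2-butene and the second-generation Grubbs catalyst converts the allyl group into the prenyl group, and the fallback comes back to the route at 14.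

Further compounds
F1 | step 1 | 3-{[(1R,2R,4R)-5-methyl-7-oxabicyclo[2.2.1]hept-5-en-2-yl]carbonyl}-1,3-oxazolidin-2-one | O=C([C@@H]1C[C@@H]2C(C)=C[C@H]1O2)N1CCOC1=O
F2 | step 4 | ester alkylborane: F3 with BH2 in place of the 6-exo-hydroxyl | O=C(OCC(F)(F)F)[C@@H]1C[C@@H]2[C@H](C)[C@@H](B)[C@H]1O2
F3 | step 4 | 2,2,2-trifluoroethyl (1S,2R,4R,5R,6R)-6-hydroxy-5-methyl-7-oxabicyclo[2.2.1]heptane-2-carboxylate | O=C(OCC(F)(F)F)[C@@H]1C[C@@H]2[C@H](C)[C@@H](O)[C@H]1O2
F4 | step 4 | 6-O-triethylsilyl ether of F3 | O=C(OCC(F)(F)F)[C@@H]1C[C@@H]2[C@H](C)[C@@H](O[Si](CC)(CC)CC)[C@H]1O2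
F5 | step 4 | N-methoxy-N-methylamide corresponding to F4 (silyl-protected Weinreb amide) | CON(C)C(=O)[C@@H]1C[C@@H]2[C@H](C)[C@@H](O[Si](CC)(CC)CC)[C@H]1O2
F6 | step 4 | methyl ketone corresponding to F4 (6-O-triethylsilyl ether of the 2-acetyl compound) | CC(=O)[C@@H]1C[C@@H]2[C@H](C)[C@@H](O[Si](CC)(CC)CC)[C@H]1O2
F7 | step 4 | potassium enolate of F6 on the methyl side | [K+].[O-]C(=C)[C@@H]1C[C@@H]2[C@H](C)[C@@H](O[Si](CC)(CC)CC)[C@H]1O2
F8 | step 4 | 6-O-triethylsilyl ether of 9 | C=C(OS(=O)(=O)C(F)(F)F)[C@@H]1C[C@@H]2[C@H](C)[C@@H](O[Si](CC)(CC)CC)[C@H]1O2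
F9 | step 7 | 2-[(1S,6S)-6-hydroxy-4-methyl-5-oxocyclohex-3-en-1-yl]prop-2-enal | C=C(C=O)[C@@H]1CC=C(C)C(=O)[C@H]1O
F10 | step 7 | (5S,6S)-6-hydroxy-5-[(3S)-3-hydroxyhexa-1,5-dien-2-yl]-2-methylcyclohex-2-en-1-one | C=C([C@H](CC=C)O)[C@@H]1CC=C(C)C(=O)[C@H]1O
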